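**Retrosynthetic overview**
- The target is opened at the inter-unit ester (C2' acid of the gem-dimethyl half with the C15 neopentyl alcohol of the other half); two tert-butyl esters are removed last.
- Both halves come from one common bicyclic alcohol: imide to methyl ester gives the C15-hydroxy half; radical removal of the C15 hydroxyl and imide to acid gives the gem-dimethyl half.
- Key step: Lewis-acid bicyclisation of an acyclic (R)-2,2-disubstituted oxirane / (E)-alkene / (Z)-allylsilane that already carries the isocitrate ether. Ring A closes first, then ring B, in one cascade; the oxirane stereocentre relays C4, C5, C10 and C9 and unveils the C15 hydroxyl.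
- The acyclic ether comes from silver-oxide O-alkylation (retention) of an Evans syn-aldol isocitrate alcohol with an allylic bromide; the allylsilane is installed afterwards by Negishi coupling.
- The allylic bromide comes from geranylacetone (alkyne formation, allylic oxidation, Sharpless epoxidation, hydride opening with hydroalumination–iodination, oxirane re-closure, bromination).

**Assumptions**
- Stereochemistry is taken exactly as in the SMILES: both isocitrate units are (1'R,2'R); drimane numbering is used for ring positions (C4, C5/C10 fusion, C9 bearing CH2O, C15 the oxygenated equatorial C4 substituent); primes denote the isocitrate (C1' bears the ether oxygen).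
- Isomerically pure (5E)-geranylacetone and monomeric methyl glyoxylate (cracked from its commercial hemiacetal) are taken as available.

**Route**

Step 1
Reactants: 1 (R)-4-benzyl-1,3-oxazolidin-2-one; 2 4-tert-butoxy-4-oxobutanoic acid (mono-tert-butyl succinate)
Product: 4 tert-butyl 4-[(4R)-4-benzyl-2-oxo-1,3-oxazolidin-3-yl]-4-oxobutanoate, via mixed pivalic anhydride 3 (not isolated)
Conditions: 2, t-BuCOCl, Et3N, THF, −20 °C; then 1, LiCl, −20 °C to rt
Reagents that add atoms: none
Why: N-acylation of the Evans auxiliary through the mixed pivalic anhydride (LiCl/Et3N protocol) is routine, leaves the tert-butyl ester untouched and creates no stereocentre.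

Step 2
Reactants: 4 tert-butyl 4-[(4R)-4-benzyl-2-oxo-1,3-oxazolidin-3-yl]-4-oxobutanoate; 5 methyl glyoxylate
Product: 7 tert-butyl (3R,4R)-3-{[(4R)-4-benzyl-2-oxo-1,3-oxazolidin-3-yl]carbonyl}-4-hydroxy-5-methoxy-5-oxopentanoate, via Z-dibutylboron enolate 6 (not isolated)
Conditions: Bu2BOTf, iPr2NEt, CH2Cl2, −78 to 0 °C; then 5, −78 to 0 °C; pH 7 buffer, MeOH, H2O2
Reagents that add atoms: none
Why: Evans syn-aldol reaction: the Z-boron enolate adds to the glyoxylate aldehyde through a Zimmerman–Traxler chair on the face away from the benzyl group, so the (R)-auxiliary sets C1' (R, carbinol) and C2' (R) in the syn relationship of the target; the γ-ester is tert-butyl so the product does not lactonise.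

Step 3
Reactants: 8 (5E)-6,10-dimethylundeca-5,9-dien-2-one (geranylacetone)
Product: 12 (6E)-7,11-dimethyldodeca-6,10-dien-2-yn-1-ol, via lithium enolate 9 (not isolated), via enol diethyl phosphate 10 (not isolated), via lithium acetylide 11 (not isolated)
Conditions: LiN(iPr)2 (1.05 equiv), THF, −78 °C; ClP(O)(OEt)2, −78 °C to rt; LiN(iPr)2 (2.3 equiv), −78 °C to rt; (CH2O)n, rt
Reagents that add atoms: paraformaldehyde (formaldehyde source), C=O
Why: Negishi methyl ketone to terminal alkyne conversion (kinetic enolate, enol phosphate, elimination with excess amide base) leaves the lithium acetylide in the flask, which is hydroxymethylated by formaldehyde; the (E)-alkene is untouched and no stereocentre is formed.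

Step 4
Reactants: 12 (6E)-7,11-dimethyldodeca-6,10-dien-2-yn-1-ol
Product: 13 (2E,6E)-2,6-dimethyldodeca-2,6-dien-10-yne-1,12-diol
Conditions: SeO2 (0.2 equiv), t-BuOOH, salicylic acid (cat.), CH2Cl2, rt
Reagents that add atoms: tert-butyl hydroperoxide, CC(C)(C)OO (oxygen relayed through catalytic SeO2, O=[Se]=O)
Why: SeO2-catalysed allylic oxidation (ene reaction then [2,3]-shift) is selective for the (E)-methyl group of the terminal trisubstituted alkene and gives the (E)-allylic alcohol needed for the next step.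

Step 5
Reactants: 13 (2E,6E)-2,6-dimethyldodeca-2,6-dien-10-yne-1,12-diol
Product: 14 (6E)-9-[(2S,3S)-3-(hydroxymethyl)-3-methyloxiran-2-yl]-7-methylnon-6-en-2-yn-1-ol
Conditions: Ti(OiPr)4, L-(+)-diethyl tartrate, t-BuOOH, 4 Å molecular sieves, CH2Cl2, −20 °C
Reagents that add atoms: tert-butyl hydroperoxide, CC(C)(C)OO
Why: Sharpless asymmetric epoxidation of the (E)-2-methylallylic alcohol with L-(+)-tartrate gives the (2S,3S)-epoxy alcohol (the propargylic alcohol is not a substrate); the quaternary C–O centre made here is the one that later controls all four ring stereocentres.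

Step 6
Reactants: 14 (6E)-9-[(2S,3S)-3-(hydroxymethyl)-3-methyloxiran-2-yl]-7-methylnon-6-en-2-yn-1-ol
Product: 16 (2Z,6E,11R)-3-iodo-7,11-dimethyldodeca-2,6-diene-1,11,12-triol, via cyclic alkenylalanate 15 (not isolated)
Conditions: LiAlH4, NaOMe, THF, 0 °C to reflux; then I2, THF, −78 °C
Reagents that add atoms: iodine, II
Why: LiAlH4 opens the 2-methyl-2,3-epoxy alcohol at the less substituted carbon (tertiary C–O centre untouched, now R by priority change) and trans-hydroaluminates the propargylic alcohol with alkoxide direction (Al at C3), so iodinolysis gives the (Z)-3-iodoallylic alcohol with retention.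

Step 7
Reactants: 16 (2Z,6E,11R)-3-iodo-7,11-dimethyldodeca-2,6-diene-1,11,12-triol
Product: 18 (2Z,6E)-3-iodo-7-methyl-10-[(2R)-2-methyloxiran-2-yl]deca-2,6-dien-1-ol, via primary tosylate 17 (not isolated)
Conditions: Bu2SnO (5 mol%), TsCl, Et3N, CH2Cl2, 0 °C; then K2CO3, MeOH, rt
Reagents that add atoms: none
Why: Tin-catalysed sulfonylation activates only the primary hydroxyl of the 1,2-diol (stannylene acetal), and base closes the 2,2-disubstituted oxirane by attack of the tertiary alkoxide on the primary tosylate, so the quaternary configuration is retained.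

Step 8
Reactants: 18 (2Z,6E)-3-iodo-7-methyl-10-[(2R)-2-methyloxiran-2-yl]deca-2,6-dien-1-ol
Product: 19 (2R)-2-[(4E,8Z)-10-bromo-8-iodo-4-methyldeca-4,8-dien-1-yl]-2-methyloxirane
Conditions: CBr4, PPh3, 2,6-lutidine, CH2Cl2, −20 to 0 °C
Reagents that add atoms: carbon tetrabromide, BrC(Br)(Br)Br
Why: Appel bromination gives the allylic bromide under neutral conditions that tolerate the oxirane and the alkenyl iodide; no stereocentre is touched.

Step 9
Reactants: 19 (2R)-2-[(4E,8Z)-10-bromo-8-iodo-4-methyldeca-4,8-dien-1-yl]-2-methyloxirane; 7 tert-butyl (3R,4R)-3-{[(4R)-4-benzyl-2-oxo-1,3-oxazolidin-3-yl]carbonyl}-4-hydroxy-5-methoxy-5-oxopentanoate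
Product: 20 tert-butyl (3R,4R)-3-{[(4R)-4-benzyl-2-oxo-1,3-oxazolidin-3-yl]carbonyl}-4-({(2Z,6E)-3-iodo-7-methyl-10-[(2R)-2-methyloxiran-2-yl]deca-2,6-dien-1-yl}oxy)-5-methoxy-5-oxopentanoate
Conditions: Ag2O, 4 Å molecular sieves, Et2O, rt, dark (7 in excess)
Reagents that add atoms: none
Why: Silver-oxide-mediated Williamson O-alkylation of the α-hydroxy ester by the allylic bromide forms the ether at oxygen with retention at C1' under non-basic conditions, avoiding retro-aldol and epimerisation.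

Step 10
Reactants: 20 the alkenyl iodide ether
Product: 21 tert-butyl (3R,4R)-3-{[(4R)-4-benzyl-2-oxo-1,3-oxazolidin-3-yl]carbonyl}-5-methoxy-4-({(2Z,6E)-7-methyl-10-[(2R)-2-methyloxiran-2-yl]-3-[(trimethylsilyl)methyl]deca-2,6-dien-1-yl}oxy)-5-oxopentanoate
Conditions: TMSCH2MgCl, ZnCl2, THF, 0 °C; then 20, Pd(PPh3)4 (5 mol%), THF, rt
Reagents that add atoms: (trimethylsilyl)methylmagnesium chloride, C[Si](C)(C)C[Mg]Cl
Why: Negishi cross-coupling of the (Z)-alkenyl iodide with the β-hydrogen-free silylmethylzinc reagent proceeds with retention of alkene geometry and tolerates esters, imide and oxirane, giving the (Z)-allylsilane terminator only after the silver step.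

Step 11
Reactants: 21 the oxirane/allylsilane ether
Product: 22 tert-butyl (3R,4R)-3-{[(4R)-4-benzyl-2-oxo-1,3-oxazolidin-3-yl]carbonyl}-4-{[(1S,4aR,5R,8aS)-5-(hydroxymethyl)-5,8a-dimethyl-2-methylidenedecahydronaphthalen-1-yl]methoxy}-5-methoxy-5-oxopentanoate
Conditions: MeAlCl2 (4 equiv), CH2Cl2, −78 °C; Et3N, then aq. potassium sodium tartrate
Reagents that add atoms: none
Why: Proposed new method: MeAlCl2 coordinates the oxirane oxygen and the C6=C7 alkene attacks the quaternary oxirane carbon from the backside (exo-mode, invertive opening) in a chair–chair fold with the CH2O–Al arm equatorial, the tertiary cation is captured by the (Z)-allylsilane and loss of silicon gives only the exocyclic alkene, so the single oxirane stereocentre fixes C4 (inversion), C5 and C10 (anti addition across the E-alkene, trans fusion) and C9 (equatorial CH2O from the Z-allylsilane); the closest known reactions are Lewis-acid epoxy-polyene bicyclisations of trisubstituted oxiranes and allylsilane-terminated cation–olefin cyclisations, and the minor C4-axial diastereomer is removed by chromatography.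

Step 12
Reactants: 22 the common bicyclic alcohol
Product: 23 3-tert-butyl 1,2-dimethyl (1R,2R)-1-{[(1S,4aR,5R,8aS)-5-(hydroxymethyl)-5,8a-dimethyl-2-methylidenedecahydronaphthalen-1-yl]methoxy}propane-1,2,3-tricarboxylate
Conditions: Sm(OTf)3 (10 mol%), MeOH, 40 °C
Reagents that add atoms: methanol, CO
Why: Lewis-acid-catalysed methanolysis of the N-acyl oxazolidinone replaces the auxiliary by OMe at the exocyclic carbonyl without base, so the β-alkoxy ester is not exposed to elimination or epimerisation.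

Step 13
Reactants: 22 the common bicyclic alcohol
Product: 25 tert-butyl (3R,4R)-3-{[(4R)-4-benzyl-2-oxo-1,3-oxazolidin-3-yl]carbonyl}-5-methoxy-5-oxo-4-{[(1S,4aS,8aS)-5,5,8a-trimethyl-2-methylidenedecahydronaphthalen-1-yl]methoxy}pentanoate, via thiocarbonylimidazolide 24 (not isolated)
Conditions: 1,1'-thiocarbonyldiimidazole, DMAP (cat.), toluene, 80 °C; then Bu3SnH, AIBN, 110 °C
Reagents that add atoms: none
Why: Barton–McCombie deoxygenation of the neopentyl primary alcohol (radical chain with Bu3SnH) turns CH2OH into the second C4 methyl group; esters, imide and the 1,1-disubstituted alkene are inert and C4 simply ceases to be a stereocentre.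

Step 14
Reactants: 25 the gem-dimethyl imide
Product: 26 (2R,3R)-2-(2-tert-butoxy-2-oxoethyl)-4-methoxy-4-oxo-3-{[(1S,4aS,8aS)-5,5,8a-trimethyl-2-methylidenedecahydronaphthalen-1-yl]methoxy}butanoic acid
Conditions: LiOH, H2O2, THF/H2O, 0 °C; then aq. Na2SO3; HCl to pH 3
Reagents that add atoms: hydrogen peroxide (as lithium hydroperoxide), OO
Why: Hydroperoxide cleavage of the Evans imide attacks the exocyclic carbonyl selectively and liberates only the C2' acid without epimerisation, while methyl and tert-butyl esters survive at 0 °C.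

Step 15
Reactants: 26 the C2' acid; 23 the C15 alcohol
Product: 28 bis(tert-butyl) ester of the target (both CH2CO2H groups as tert-butyl esters), via mixed anhydride 27 (not isolated)
Conditions: 26, 2,4,6-trichlorobenzoyl chloride, Et3N, toluene, rt; then 23, DMAP, toluene, rt
Reagents that add atoms: none
Why: Yamaguchi esterification through the mixed trichlorobenzoic anhydride and DMAP acylates the hindered neopentyl alcohol; limited DMAP at room temperature preserves the C2' stereocentre.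

Step 16
Reactants: 28 bis(tert-butyl) ester of the target
Product: 30 target compound CNP0139922.3, via bis(trimethylsilyl) ester 29 (not isolated)
Conditions: TMSOTf, 2,6-lutidine, CH2Cl2, 0 °C; then H2O
Reagents that add atoms: none
Why: Silyl-triflate cleavage of tert-butyl esters (transfer to silyl esters with loss of isobutene under lutidine buffering, then hydrolysis) removes both tert-butyl groups without protic acid, so the exocyclic alkenes, methyl esters, neopentyl ester and ethers are untouched.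

**Compound list**

1 | (R)-4-benzyl-1,3-oxazolidin-2-one | O=C1N[C@H](Cc2ccccc2)CO1 | starting material
2 | 4-tert-butoxy-4-oxobutanoic acid | CC(C)(C)OC(=O)CCC(=O)O | starting material
3 | mixed anhydride of 2 with pivalic acid | CC(C)(C)OC(=O)CCC(=O)OC(=O)C(C)(C)C | intermediate (not isolated)
4 | tert-butyl 4-[(4R)-4-benzyl-2-oxo-1,3-oxazolidin-3-yl]-4-oxobutanoate | CC(C)(C)OC(=O)CCC(=O)N1[C@H](Cc2ccccc2)COC1=O | intermediate
5 | methyl glyoxylate | COC(=O)C=O | starting material
6 | Z-dibutylboron enolate of 4 | CCCCB(CCCC)O/C(=C\CC(=O)OC(C)(C)C)N1[C@H](Cc2ccccc2)COC1=O | intermediate (not isolated)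
7 | tert-butyl (3R,4R)-3-{[(4R)-4-benzyl-2-oxo-1,3-oxazolidin-3-yl]carbonyl}-4-hydroxy-5-methoxy-5-oxopentanoate | COC(=O)[C@H](O)[C@@H](CC(=O)OC(C)(C)C)C(=O)N1[C@H](Cc2ccccc2)COC1=O | intermediate
8 | (5E)-6,10-dimethylundeca-5,9-dien-2-one (geranylacetone) | CC(=O)CC/C=C(C)/CCC=C(C)C | starting material
9 | kinetic lithium enolate of 8 | [Li]OC(=C)CC/C=C(C)/CCC=C(C)C | intermediate (not isolated)
10 | diethyl (5E)-6,10-dimethylundeca-1,5,9-trien-2-yl phosphate | C=C(OP(=O)(OCC)OCC)CC/C=C(C)/CCC=C(C)C | intermediate (not isolated)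
11 | lithium acetylide of (5E)-6,10-dimethylundeca-5,9-dien-1-yne | [Li]C#CCC/C=C(C)/CCC=C(C)C | intermediate (not isolated)
12 | (6E)-7,11-dimethyldodeca-6,10-dien-2-yn-1-ol | OCC#CCC/C=C(C)/CCC=C(C)C | intermediate
13 | (2E,6E)-2,6-dimethyldodeca-2,6-dien-10-yne-1,12-diol | OCC#CCC/C=C(C)/CC/C=C(C)/CO | intermediate
14 | (6E)-9-[(2S,3S)-3-(hydroxymethyl)-3-methyloxiran-2-yl]-7-methylnon-6-en-2-yn-1-ol | OCC#CCC/C=C(C)/CC[C@@H]1O[C@@]1(C)CO | intermediate
15 | cyclic (Z)-alkenylalanate (five-membered O–Al–C=C chelate; distal diol as lithium alkoxides) | [Li+].[AlH2-]1OCC=C1CC/C=C(C)/CCC[C@@](C)(O[Li])CO[Li] | intermediate (not isolated)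
16 | (2Z,6E,11R)-3-iodo-7,11-dimethyldodeca-2,6-diene-1,11,12-triol | OC/C=C(\I)/CC/C=C(C)/CCC[C@@](C)(O)CO | intermediate
17 | (2R,6E,10Z)-2,12-dihydroxy-10-iodo-2,6-dimethyldodeca-6,10-dien-1-yl 4-methylbenzenesulfonate | OC/C=C(\I)/CC/C=C(C)/CCC[C@@](C)(O)COS(=O)(=O)c1ccc(C)cc1 | intermediate (not isolated)
18 | (2Z,6E)-3-iodo-7-methyl-10-[(2R)-2-methyloxiran-2-yl]deca-2,6-dien-1-ol | OC/C=C(\I)/CC/C=C(C)/CCC[C@]1(C)CO1 | intermediate
19 | (2R)-2-[(4E,8Z)-10-bromo-8-iodo-4-methyldeca-4,8-dien-1-yl]-2-methyloxirane | BrC/C=C(\I)/CC/C=C(C)/CCC[C@]1(C)CO1 | intermediate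
20 | tert-butyl (3R,4R)-3-{[(4R)-4-benzyl-2-oxo-1,3-oxazolidin-3-yl]carbonyl}-4-({(2Z,6E)-3-iodo-7-methyl-10-[(2R)-2-methyloxiran-2-yl]deca-2,6-dien-1-yl}oxy)-5-methoxy-5-oxopentanoate | O(C/C=C(\I)/CC/C=C(C)/CCC[C@]1(C)CO1)[C@@H](C(=O)OC)[C@@H](CC(=O)OC(C)(C)C)C(=O)N1[C@H](Cc2ccccc2)COC1=O | intermediate
21 | same ether with 3-[(trimethylsilyl)methyl] in place of 3-iodo (2Z,6E) | O(C/C=C(\C[Si](C)(C)C)/CC/C=C(C)/CCC[C@]1(C)CO1)[C@@H](C(=O)OC)[C@@H](CC(=O)OC(C)(C)C)C(=O)N1[C@H](Cc2ccccc2)COC1=O | intermediate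
22 | tert-butyl (3R,4R)-3-{[(4R)-4-benzyl-2-oxo-1,3-oxazolidin-3-yl]carbonyl}-4-{[(1S,4aR,5R,8aS)-5-(hydroxymethyl)-5,8a-dimethyl-2-methylidenedecahydronaphthalen-1-yl]methoxy}-5-methoxy-5-oxopentanoate | OC[C@]1(C)CCC[C@]2(C)[C@@H](CO[C@@H](C(=O)OC)[C@@H](CC(=O)OC(C)(C)C)C(=O)N3[C@H](Cc4ccccc4)COC3=O)C(=C)CC[C@@H]12 | intermediate
23 | 3-tert-butyl 1,2-dimethyl (1R,2R)-1-{[(1S,4aR,5R,8aS)-5-(hydroxymethyl)-5,8a-dimethyl-2-methylidenedecahydronaphthalen-1-yl]methoxy}propane-1,2,3-tricarboxylate | OC[C@]1(C)CCC[C@]2(C)[C@@H](CO[C@@H](C(=O)OC)[C@@H](CC(=O)OC(C)(C)C)C(=O)OC)C(=C)CC[C@@H]12 | intermediate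
24 | O-(imidazol-1-ylthiocarbonyl) derivative of 22 at the C15 oxygen | S=C(n1ccnc1)OC[C@]1(C)CCC[C@]2(C)[C@@H](CO[C@@H](C(=O)OC)[C@@H](CC(=O)OC(C)(C)C)C(=O)N3[C@H](Cc4ccccc4)COC3=O)C(=C)CC[C@@H]12 | intermediate (not isolated)
25 | tert-butyl (3R,4R)-3-{[(4R)-4-benzyl-2-oxo-1,3-oxazolidin-3-yl]carbonyl}-5-methoxy-5-oxo-4-{[(1S,4aS,8aS)-5,5,8a-trimethyl-2-methylidenedecahydronaphthalen-1-yl]methoxy}pentanoate | C=C1CC[C@H]2C(C)(C)CCC[C@]2(C)[C@H]1CO[C@@H](C(=O)OC)[C@@H](CC(=O)OC(C)(C)C)C(=O)N1[C@H](Cc2ccccc2)COC1=O | intermediate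
26 | (2R,3R)-2-(2-tert-butoxy-2-oxoethyl)-4-methoxy-4-oxo-3-{[(1S,4aS,8aS)-5,5,8a-trimethyl-2-methylidenedecahydronaphthalen-1-yl]methoxy}butanoic acid | C=C1CC[C@H]2C(C)(C)CCC[C@]2(C)[C@H]1CO[C@@H](C(=O)OC)[C@@H](CC(=O)OC(C)(C)C)C(=O)O | intermediate
27 | mixed anhydride of 26 with 2,4,6-trichlorobenzoic acid | C=C1CC[C@H]2C(C)(C)CCC[C@]2(C)[C@H]1CO[C@@H](C(=O)OC)[C@@H](CC(=O)OC(C)(C)C)C(=O)OC(=O)c1c(Cl)cc(Cl)cc1Cl | intermediate (not isolated)
28 | bis(tert-butyl) ester of the target | C=C1CC[C@H]2C(C)(C)CCC[C@]2(C)[C@H]1CO[C@@H](C(=O)OC)[C@@H](CC(=O)OC(C)(C)C)C(=O)OC[C@]1(C)CCC[C@]2(C)[C@@H](CO[C@@H](C(=O)OC)[C@@H](CC(=O)OC(C)(C)C)C(=O)OC)C(=C)CC[C@@H]12 | intermediate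
29 | bis(trimethylsilyl) ester of the target | C=C1CC[C@H]2C(C)(C)CCC[C@]2(C)[C@H]1CO[C@@H](C(=O)OC)[C@@H](CC(=O)O[Si](C)(C)C)C(=O)OC[C@]1(C)CCC[C@]2(C)[C@@H](CO[C@@H](C(=O)OC)[C@@H](CC(=O)O[Si](C)(C)C)C(=O)OC)C(=C)CC[C@@H]12 | intermediate (not isolated)
30 | CNP0139922.3 | C=C1CC[C@H]2C(C)(C)CCC[C@]2(C)[C@H]1CO[C@@H](C(=O)OC)[C@@H](CC(=O)O)C(=O)OC[C@]1(C)CCC[C@]2(C)[C@@H](CO[C@@H](C(=O)OC)[C@@H](CC(=O)O)C(=O)OC)C(=C)CC[C@@H]12 | target

**Step count and risk**

Total step count: 16 (step 11 is run once; its product 22 feeds both halves).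
Longest linear sequence: 13 steps (8 → 12 → 13 → 14 → 16 → 18 → 19 → 20 → 21 → 22 → 25 → 26 → 28 → 30; steps 3–11 and 13–16).

Steps most likely to fail:

1. Step 11 (oxirane-relayed bicyclisation). Risks are partial ionisation to a free tertiary cation (loss of stereochemical transfer), an axial CH2O fold, hydride shift to the aldehyde, or Lewis-acid 1,4-elimination of the silylated allylic ether. The fallback sets out from 7 and comes back at 22; it moves the stereochemical relay to a secondary C–O centre that is not a reacting centre and closes the rings by a radical cascade. Silver-oxide O-alkylation of 7 with commercial (2E,6E)-farnesyl bromide gives the farnesyl ether F1. SeO2/t-BuOOH oxidation of the terminal (E)-methyl group gives the allylic alcohol F2. Sharpless epoxidation with L-(+)-diethyl tartrate gives the (10S,11S)-epoxy alcohol F3, which TBSCl/imidazole converts into the silyl ether F4. Titanocene monochloride (from Cp2TiCl2 and Mn, THF) opens the trisubstituted oxirane homolytically; the tertiary radical closes both rings and terminates to the exocyclic alkene, giving the 3β-hydroxy bicycle F5. Barton–McCombie removal of the C3 hydroxyl through the thiocarbonylimidazolide F6 gives the silyl ether F7, and HF·pyridine returns 22.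

2. Step 13 (radical deoxygenation of a neopentyl primary alcohol; slow fragmentation of the primary thiocarbonyl adduct). The fallback sets out from 22 and comes back at 25; it is ionic rather than radical. Dess–Martin oxidation gives the neopentyl aldehyde F8, condensation with TsNHNH2 gives the tosylhydrazone F9, and catecholborane followed by NaOAc·3H2O reduces the hydrazone with loss of sulfinate and nitrogen to the methyl group of 25.

3. Step 12 (Lewis-acid methanolysis of a hindered β-alkoxy imide; slow turnover or alkene isomerisation by adventitious acid). The fallback sets out from 22 and comes back at 23; it is hydrolysis then O-methylation. LiOH/H2O2 cleaves the imide to the hydroxy acid F10, and TMSCHN2 in MeOH/toluene methylates the acid to 23.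

**Further compounds**

F1 | step 11 | (2E,6E)-farnesyl ether of 7 | O(C/C=C(C)/CC/C=C(C)/CCC=C(C)C)[C@@H](C(=O)OC)[C@@H](CC(=O)OC(C)(C)C)C(=O)N1[C@H](Cc2ccccc2)COC1=O
F2 | step 11 | (2E,6E,10E)-12-hydroxyfarnesyl ether of 7 | O(C/C=C(C)/CC/C=C(C)/CC/C=C(C)/CO)[C@@H](C(=O)OC)[C@@H](CC(=O)OC(C)(C)C)C(=O)N1[C@H](Cc2ccccc2)COC1=O
F3 | step 11 | (10S,11S)-10,11-epoxy-12-hydroxyfarnesyl ether of 7 | O(C/C=C(C)/CC/C=C(C)/CC[C@@H]1O[C@@]1(C)CO)[C@@H](C(=O)OC)[C@@H](CC(=O)OC(C)(C)C)C(=O)N1[C@H](Cc2ccccc2)COC1=O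
F4 | step 11 | 12-O-tert-butyldimethylsilyl ether of F3 | O(C/C=C(C)/CC/C=C(C)/CC[C@@H]1O[C@@]1(C)CO[Si](C)(C)C(C)(C)C)[C@@H](C(=O)OC)[C@@H](CC(=O)OC(C)(C)C)C(=O)N1[C@H](Cc2ccccc2)COC1=O
F5 | step 11 | 3β-hydroxy-15-O-silyl analogue of 22 (3S) | CC(C)(C)[Si](C)(C)OC[C@]1(C)[C@@H](O)CC[C@]2(C)[C@@H](CO[C@@H](C(=O)OC)[C@@H](CC(=O)OC(C)(C)C)C(=O)N3[C@H](Cc4ccccc4)COC3=O)C(=C)CC[C@@H]12
F6 | step 11 | 3-O-(imidazol-1-ylthiocarbonyl) derivative of F5 | CC(C)(C)[Si](C)(C)OC[C@]1(C)[C@@H](OC(=S)n2ccnc2)CC[C@]2(C)[C@@H](CO[C@@H](C(=O)OC)[C@@H](CC(=O)OC(C)(C)C)C(=O)N3[C@H](Cc4ccccc4)COC3=O)C(=C)CC[C@@H]12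
F7 | step 11 | 15-O-tert-butyldimethylsilyl ether of 22 | CC(C)(C)[Si](C)(C)OC[C@]1(C)CCC[C@]2(C)[C@@H](CO[C@@H](C(=O)OC)[C@@H](CC(=O)OC(C)(C)C)C(=O)N3[C@H](Cc4ccccc4)COC3=O)C(=C)CC[C@@H]12
F8 | step 13 | C15 aldehyde from 22 | O=C[C@]1(C)CCC[C@]2(C)[C@@H](CO[C@@H](C(=O)OC)[C@@H](CC(=O)OC(C)(C)C)C(=O)N3[C@H](Cc4ccccc4)COC3=O)C(=C)CC[C@@H]12
F9 | step 13 | tosylhydrazone of F8 | Cc1ccc(cc1)S(=O)(=O)NN=C[C@]1(C)CCC[C@]2(C)[C@@H](CO[C@@H](C(=O)OC)[C@@H](CC(=O)OC(C)(C)C)C(=O)N3[C@H](Cc4ccccc4)COC3=O)C(=C)CC[C@@H]12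
F10 | step 12 | hydroxy acid from 22 (C2' carboxylic acid, C15 alcohol) | OC[C@]1(C)CCC[C@]2(C)[C@@H](CO[C@@H](C(=O)OC)[C@@H](CC(=O)OC(C)(C)C)C(=O)O)C(=C)CC[C@@H]12
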